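**Plan**
1. Retrosynthesis first adjusts oxidation levels only: C9 and the side-chain carbinol go back to the acyl level (C9 as an N-acyl oxazolidinone, the side chain as a methyl cinnamate) and the guaiacyl phenol to a pivalate.
2. The one skeletal cut between the aryl halves is C7–C8, an aldol bond. C7 is the benzylic carbinol carbon on the guaiacyl ring and lies β to C9; C8 carries the ether oxygen of the syringyl ring. C8 is therefore the α-carbon of an aryloxyacetyl enolate and C7 the carbonyl carbon of O-pivaloylvanillin.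
3. The aryl ether O–CH2 bond and the N–C9 bond are cut next, back to methyl sinapate, tert-butyl bromoacetate and (S)-4-benzyloxazolidin-2-one.
4. Forward: ether, acid and imide are built on the syringyl half; a boron aldol joins the halves; NaBH4 turns C9 into CH2OH and returns the auxiliary; one DIBAL-H step makes the allylic alcohol and frees the phenol. No ring is formed.
5. Stereochemistry: C7 and C8 both arise in the aldol. The syn (7,8-threo) relation comes from the (Z)-boron enolate in a chair transition state, the absolute sense from the (S)-benzyl auxiliary, and the E-alkene from methyl sinapate.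

Key step: step 5

Remark: neolignan numbering is used (C7 benzylic carbinol, C8 aryloxy carbon, C9 CH2OH); the (7R,8R) target is the 7,8-threo isomer, which is the syn isomer in the aldol (zigzag) sense, and methyl sinapate is taken as a commercial material.

**Route**

Step 1
Reactants: 1 methyl sinapate [methyl (E)-3-(4-hydroxy-3,5-dimethoxyphenyl)prop-2-enoate]; 2 tert-butyl bromoacetate
Product: 3 methyl (E)-3-[4-(2-tert-butoxy-2-oxoethoxy)-3,5-dimethoxyphenyl]prop-2-enoate
Conditions: K2CO3, DMF, rt → 50 °C
Reagents that add atoms: none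
Why: Williamson ether synthesis, in which the phenoxide of 1 (the only acidic OH) displaces bromide from the activated α-bromo ester by SN2; no stereocentre is formed and the E-alkene is untouched.

Step 2
Reactants: 3 methyl (E)-3-[4-(2-tert-butoxy-2-oxoethoxy)-3,5-dimethoxyphenyl]prop-2-enoate
Product: 4 {2,6-dimethoxy-4-[(E)-3-methoxy-3-oxoprop-1-en-1-yl]phenoxy}acetic acid
Conditions: TFA, CH2Cl2, 0 °C → rt
Reagents that add atoms: none
Why: Acidolysis of the tert-butyl ester (loss of the tert-butyl cation as isobutene) should free the acid, while the methyl cinnamate and the aryl ethers cannot ionise in this way.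

Step 3
Reactants: 4 {2,6-dimethoxy-4-[(E)-3-methoxy-3-oxoprop-1-en-1-yl]phenoxy}acetic acid; 5 (S)-4-benzyloxazolidin-2-one
Product: 7 methyl (E)-3-(4-{2-[(4S)-4-benzyl-2-oxo-1,3-oxazolidin-3-yl]-2-oxoethoxy}-3,5-dimethoxyphenyl)prop-2-enoate, via mixed pivalic anhydride 6 (not isolated)
Conditions: PivCl, Et3N, THF, −20 °C; then LiCl, 5, −20 °C → rt
Reagents that add atoms: none
Why: N-acylation of the oxazolidinone through the mixed pivalic anhydride (LiCl/Et3N procedure); the hindered pivaloyl carbonyl directs attack to the aryloxyacetyl carbonyl, and the C4 stereocentre of 5 is not involved.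

Step 4
Reactants: 8 vanillin (4-hydroxy-3-methoxybenzaldehyde)
Product: 9 4-formyl-2-methoxyphenyl 2,2-dimethylpropanoate (O-pivaloylvanillin)
Conditions: PivCl, Et3N, DMAP (cat.), CH2Cl2, 0 °C → rt
Reagents that add atoms: pivaloyl chloride, CC(C)(C)C(=O)Cl
Why: DMAP-catalysed O-acylation of the phenol; the pivalate is chosen because it has no α-hydrogen for the boron enolisation, should survive NaBH4 and is removed by DIBAL-H in step 7.

Step 5
Reactants: 7 methyl (E)-3-(4-{2-[(4S)-4-benzyl-2-oxo-1,3-oxazolidin-3-yl]-2-oxoethoxy}-3,5-dimethoxyphenyl)prop-2-enoate; 9 4-formyl-2-methoxyphenyl 2,2-dimethylpropanoate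
Product: 12 syn-aldol adduct 4-{(1R,2S)-3-[(4S)-4-benzyl-2-oxo-1,3-oxazolidin-3-yl]-2-{2,6-dimethoxy-4-[(E)-3-methoxy-3-oxoprop-1-en-1-yl]phenoxy}-1-hydroxy-3-oxopropyl}-2-methoxyphenyl 2,2-dimethylpropanoate, via dibutylboron Z-enolate 10 (not isolated), via dibutylboron aldolate 11 (not isolated)
Conditions: Bu2BOTf (1.2 equiv), iPr2NEt (1.4 equiv), CH2Cl2, −78 → 0 °C; 9, −78 → 0 °C; then pH 7 buffer, MeOH, 30% H2O2, 0 °C
Reagents that add atoms: none
Why: Bu2BOTf/iPr2NEt should enolise only the imide CH2 of 7 (the cinnamate has only a vinylic α-hydrogen and the pivalate of 9 has none), giving the chelation-free (Z)-O-boron enolate 10, which adds to the aldehyde through a closed chair-like Zimmerman–Traxler transition state. The closest known reaction type is the Evans boron syn-aldol of N-glycolyl and N-(aryloxyacetyl)oxazolidinones. No ring of the product is closed; the only ring involved is the transient six-membered boron chair. C8 is controlled by the auxiliary: in the dipole-opposed rotamer of 10 the benzyl group at C4 of the oxazolidinone blocks one enolate face, so the aldehyde bonds to the other. C7 is controlled by the (Z)-enolate geometry together with the chair, in which the aryl group of 9 sits equatorial, which gives the 2,3-syn (7,8-threo) relation. The step needs syn simple diastereoselection, auxiliary-controlled facial selection and chemoselective enolisation, secured respectively by the tight boron chair, the (S)-benzyl auxiliary and the high acidity of the boron-complexed imide CH2 flanked by the aryloxy oxygen.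

Step 6
Reactants: 12 syn-aldol adduct
Product: 13 4-[(1R,2R)-2-{2,6-dimethoxy-4-[(E)-3-methoxy-3-oxoprop-1-en-1-yl]phenoxy}-1,3-dihydroxypropyl]-2-methoxyphenyl 2,2-dimethylpropanoate
Conditions: NaBH4, THF/H2O (4:1), 0 °C → rt
Reagents that add atoms: none
Why: Reductive cleavage of the N-acyl oxazolidinone, in which hydride attacks the exocyclic imide carbonyl and the aldehyde formed is reduced on; the conjugated methyl ester and the hindered aryl pivalate should be left, C7 and C8 are not touched (only the C8 descriptor changes) and the auxiliary 5 is returned.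

Step 7
Reactants: 13 4-[(1R,2R)-2-{2,6-dimethoxy-4-[(E)-3-methoxy-3-oxoprop-1-en-1-yl]phenoxy}-1,3-dihydroxypropyl]-2-methoxyphenyl 2,2-dimethylpropanoate
Product: 14 (1R,2R)-1-(4-hydroxy-3-methoxyphenyl)-2-{4-[(E)-3-hydroxyprop-1-en-1-yl]-2,6-dimethoxyphenoxy}propane-1,3-diol
Conditions: DIBAL-H (ca. 8 equiv), CH2Cl2/THF, −78 → 0 °C; aq. Rochelle salt
Reagents that add atoms: none
Why: DIBAL-H 1,2-reduction of the cinnamate ester to the allylic alcohol with retention of the E-alkene, with reductive cleavage of the aryl pivalate in the same flask; the two free hydroxyls are carried as aluminium alkoxides and the stereocentres are not involved.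

**Compound list**
1 | methyl sinapate, methyl (E)-3-(4-hydroxy-3,5-dimethoxyphenyl)prop-2-enoate | COC(=O)/C=C/c1cc(OC)c(O)c(OC)c1 | starting material
2 | tert-butyl bromoacetate | CC(C)(C)OC(=O)CBr | starting material
3 | methyl (E)-3-[4-(2-tert-butoxy-2-oxoethoxy)-3,5-dimethoxyphenyl]prop-2-enoate | COC(=O)/C=C/c1cc(OC)c(OCC(=O)OC(C)(C)C)c(OC)c1 | intermediate
4 | {2,6-dimethoxy-4-[(E)-3-methoxy-3-oxoprop-1-en-1-yl]phenoxy}acetic acid | COC(=O)/C=C/c1cc(OC)c(OCC(=O)O)c(OC)c1 | intermediate
5 | (S)-4-benzyloxazolidin-2-one | O=C1N[C@@H](Cc2ccccc2)CO1 | starting material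
6 | mixed anhydride of 4 with pivalic acid | COC(=O)/C=C/c1cc(OC)c(OCC(=O)OC(=O)C(C)(C)C)c(OC)c1 | intermediate
7 | methyl (E)-3-(4-{2-[(4S)-4-benzyl-2-oxo-1,3-oxazolidin-3-yl]-2-oxoethoxy}-3,5-dimethoxyphenyl)prop-2-enoate | COC(=O)/C=C/c1cc(OC)c(OCC(=O)N2[C@@H](Cc3ccccc3)COC2=O)c(OC)c1 | intermediate
8 | vanillin | COc1cc(C=O)ccc1O | starting material
9 | 4-formyl-2-methoxyphenyl 2,2-dimethylpropanoate | COc1cc(C=O)ccc1OC(=O)C(C)(C)C | intermediate
10 | (Z)-dibutylboron enolate of 7 | CCCCB(CCCC)O/C(=C\Oc1c(OC)cc(/C=C/C(=O)OC)cc1OC)N1[C@@H](Cc2ccccc2)COC1=O | intermediate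
11 | dibutylboron aldolate (7-O-BBu2 derivative of 12) | COc1cc([C@@H](OB(CCCC)CCCC)[C@@H](C(=O)N2[C@@H](Cc3ccccc3)COC2=O)Oc4c(OC)cc(/C=C/C(=O)OC)cc4OC)ccc1OC(=O)C(C)(C)C | intermediate
12 | syn-aldol adduct, (2S,3R)-acyl chain on the (4S)-oxazolidinone | COc1cc([C@@H](O)[C@@H](C(=O)N2[C@@H](Cc3ccccc3)COC2=O)Oc4c(OC)cc(/C=C/C(=O)OC)cc4OC)ccc1OC(=O)C(C)(C)C | intermediate
13 | 4-[(1R,2R)-2-{2,6-dimethoxy-4-[(E)-3-methoxy-3-oxoprop-1-en-1-yl]phenoxy}-1,3-dihydroxypropyl]-2-methoxyphenyl 2,2-dimethylpropanoate | COc1cc([C@@H](O)[C@@H](CO)Oc2c(OC)cc(/C=C/C(=O)OC)cc2OC)ccc1OC(=O)C(C)(C)C | intermediate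
14 | (1R,2R)-1-(4-hydroxy-3-methoxyphenyl)-2-{4-[(E)-3-hydroxyprop-1-en-1-yl]-2,6-dimethoxyphenoxy}propane-1,3-diol | COc1cc([C@@H](O)[C@@H](CO)Oc2c(OC)cc(/C=C/CO)cc2OC)ccc1O | target

**Step count and risks**
Total steps: 7. Longest linear sequence: 6 (steps 1, 2, 3, 5, 6, 7); step 4 is the one-step side branch.

Steps most likely to fail:

1. Step 5. The enolisation of the hindered 2,6-dimethoxyaryloxyacetyl imide may be slow or incomplete, or the syn/anti or facial selectivity in the boron chair may erode. The fallback sets out from 3 and 9 and gives up auxiliary control for a stereoconvergent reduction. The lithium enolate of 3 (LiHMDS, THF, −78 °C) is added to 9 and should give, without stereocontrol, the tert-butyl 2-aryloxy-3-hydroxy ester F1 as a mixture of diastereomers. Dess–Martin oxidation should then give the configurationally labile α-aryloxy β-keto ester F2. Asymmetric transfer hydrogenation with dynamic kinetic resolution (RuCl(p-cymene)[(S,S)-TsDPEN], HCO2H/Et3N) should funnel both enantiomers of F2 into the tert-butyl (2S,3R)-syn-hydroxy ester F3. The syn preference is that known for α-alkoxy β-keto esters, and the usual facial sense of this catalyst for aryl ketones corresponds to 7R. Excess DIBAL-H then reduces the tert-butyl ester, the methyl cinnamate and the pivalate together, and the fallback comes back to the route at 14.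

2. Step 7. The aryl pivalate may be cleaved incompletely at the temperature the allylic system tolerates. The aluminium-bound benzylic alkoxide at C7, para to the freed phenoxide, may ionise, with loss or epimerisation of the C7 oxygen. The polar product may also be held on aluminium salts. The fallback sets out from 13 and masks the hydroxyls before the hydride step. TESCl/imidazole (DMF) should give the 7,9-bis(triethylsilyl) ether of 13 F4. DIBAL-H (CH2Cl2, −78 °C) should then give the 7,9-bis(triethylsilyl) ether of 14 F5, which is lipophilic and carries no aluminium alkoxide at C7. TBAF buffered with AcOH (THF, 0 °C) removes both silyl groups, and the fallback comes back to the route at 14.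

3. Step 6. The free β-hydroxy imide may undergo retro-aldol cleavage or C8 epimerisation under the basic borohydride conditions, or hydride may attack the ring carbonyl of the oxazolidinone. The fallback sets out from 12. TESOTf/2,6-lutidine (CH2Cl2, −78 °C) should give the 7-O-triethylsilyl ether of 12 F6, in which no alkoxide can form. LiBH4 (THF, 1 equiv MeOH, 0 °C) should then give the 7-O-triethylsilyl ether of 13 F7 and return the auxiliary. HF·pyridine (THF/pyridine, 0 °C) removes the silyl group, and the fallback comes back to the route at 13.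

**Further compounds**
F1 | step 5 | tert-butyl 2-{2,6-dimethoxy-4-[(E)-3-methoxy-3-oxoprop-1-en-1-yl]phenoxy}-3-hydroxy-3-[3-methoxy-4-(pivaloyloxy)phenyl]propanoate, mixture of diastereomers | COc1cc(C(O)C(C(=O)OC(C)(C)C)Oc2c(OC)cc(/C=C/C(=O)OC)cc2OC)ccc1OC(=O)C(C)(C)C
F2 | step 5 | tert-butyl 2-{2,6-dimethoxy-4-[(E)-3-methoxy-3-oxoprop-1-en-1-yl]phenoxy}-3-[3-methoxy-4-(pivaloyloxy)phenyl]-3-oxopropanoate, racemic | COc1cc(C(=O)C(C(=O)OC(C)(C)C)Oc2c(OC)cc(/C=C/C(=O)OC)cc2OC)ccc1OC(=O)C(C)(C)C
F3 | step 5 | tert-butyl (2S,3R)-2-{2,6-dimethoxy-4-[(E)-3-methoxy-3-oxoprop-1-en-1-yl]phenoxy}-3-hydroxy-3-[3-methoxy-4-(pivaloyloxy)phenyl]propanoate | COc1cc([C@@H](O)[C@@H](C(=O)OC(C)(C)C)Oc2c(OC)cc(/C=C/C(=O)OC)cc2OC)ccc1OC(=O)C(C)(C)C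
F4 | step 7 | 7,9-bis(triethylsilyl) ether of 13 | COc1cc([C@@H](O[Si](CC)(CC)CC)[C@@H](CO[Si](CC)(CC)CC)Oc2c(OC)cc(/C=C/C(=O)OC)cc2OC)ccc1OC(=O)C(C)(C)C
F5 | step 7 | 7,9-bis(triethylsilyl) ether of 14 | COc1cc([C@@H](O[Si](CC)(CC)CC)[C@@H](CO[Si](CC)(CC)CC)Oc2c(OC)cc(/C=C/CO)cc2OC)ccc1O
F6 | step 6 | 7-O-triethylsilyl ether of 12 | COc1cc([C@@H](O[Si](CC)(CC)CC)[C@@H](C(=O)N2[C@@H](Cc3ccccc3)COC2=O)Oc4c(OC)cc(/C=C/C(=O)OC)cc4OC)ccc1OC(=O)C(C)(C)C
F7 | step 6 | 7-O-triethylsilyl ether of 13 | COc1cc([C@@H](O[Si](CC)(CC)CC)[C@@H](CO)Oc2c(OC)cc(/C=C/C(=O)OC)cc2OC)ccc1OC(=O)C(C)(C)C
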